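The hexasubstituted central ring (C1–C6 in SMILES order: ester oxygens on C1 and C4, free hydroxyls on C2 and C5, aryls on C3 and C6) is opened across C4–C5 to a squarate-derived cyclobutenone. This precursor carries the future C3 aryl and C2 benzyloxy group on its ring alkene and, on its sp3 carbon, a triethylsilyloxy group (future O–C1) and a (Z)-1-aryl-2-benzyloxyvinyl arm (future C6 and C5). One thermal operation unfolds it, through a dienylketene, into the complete arene with O–C4 as a free phenol and O–C1 silylated, so the two different esters go on in turn and a single hydrogenolysis of five benzyl ethers finishes the route.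

Key step: step 6

Remark: C1 and C4 have identical surroundings (hydroxyl on one side, aryl on the other, in the same sense), so either para oxygen may take either acyl group; the base-stable 3-phenylpropanoate is put on first and the β-alkoxy ester last, and reagents without a number are taken as commercial.

Step 1
Reactants: 1 squaric acid
Product: 2 dibenzyl squarate (3,4-bis(benzyloxy)cyclobut-3-ene-1,2-dione)
Conditions: BnOH (excess), toluene, reflux, Dean–Stark
Reagents that add atoms: benzyl alcohol, OCc1ccccc1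
Why: Azeotropic esterification of the strongly acidic vinylogous diacid, which catalyses its own ester formation as in the usual preparation of dialkyl squarates.

Step 2
Reactants: 3 1-(benzyloxy)-4-bromobenzene; 2 dibenzyl squarate
Product: 7 3-(benzyloxy)-4-(4-benzyloxyphenyl)cyclobut-3-ene-1,2-dione, via 4-(benzyloxy)phenyllithium 4 (not isolated), via lithium alkoxide adduct 5 (not isolated), via trifluoroacetate ester 6 (not isolated)
Conditions: n-BuLi, THF, −78 °C; then 2, −78 °C; then (CF3CO)2O, −78 °C; aq. NaHCO3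
Reagents that add atoms: water, O
Why: Bromine–lithium exchange and 1,2-addition of the aryllithium to one of the two equivalent squarate carbonyls, then trifluoroacetylation of the alkoxide, which triggers ionisation and hydrolytic loss of one benzyloxy group to the transposed dione (the established squarate-to-cyclobutenedione sequence).

Step 3
Reactants: 8 4-(benzyloxy)benzaldehyde; 9 (benzyloxymethyl)triphenylphosphonium chloride
Product: 11 1-(benzyloxy)-4-[2-(benzyloxy)ethenyl]benzene (E/Z mixture), via benzyloxymethylene ylide 10 (not isolated)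
Conditions: KOt-Bu, THF, 0 °C; then 8, 0 °C → rt
Reagents that add atoms: none
Why: Wittig olefination with a non-stabilised alkoxymethylene ylide, where the E/Z ratio is irrelevant because both isomers converge in step 4.

Step 4
Reactants: 11 1-(benzyloxy)-4-[2-(benzyloxy)ethenyl]benzene
Product: 13 1-(benzyloxy)-4-[(Z)-2-(benzyloxy)-1-bromoethenyl]benzene, via vicinal dibromide 12 (not isolated)
Conditions: Br2 (1.0 equiv), CH2Cl2, −78 °C; then Et3N, −78 °C → rt
Reagents that add atoms: bromine, BrBr
Why: Bromine addition to the enol ether then amine-induced dehydrobromination (loss of the anomeric bromide and the acidic benzylic proton) is the standard entry to β-bromo enol ethers, and the isomer with Br cis to OBn (aryl cis to H) should predominate as the less congested one.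

Step 5
Reactants: 13 1-(benzyloxy)-4-[(Z)-2-(benzyloxy)-1-bromoethenyl]benzene; 7 3-(benzyloxy)-4-(4-benzyloxyphenyl)cyclobut-3-ene-1,2-dione
Product: 16 3-(benzyloxy)-4-[(Z)-2-(benzyloxy)-1-(4-benzyloxyphenyl)ethenyl]-2-(4-benzyloxyphenyl)-4-(triethylsilyloxy)cyclobut-2-en-1-one (racemic), via alkenyllithium 14 (not isolated), via lithium alkoxide 15 (not isolated)
Conditions: t-BuLi (2 equiv), THF, −78 °C; cannulated into 7, THF, −78 °C; then TESOTf, −78 → −20 °C
Reagents that add atoms: triethylsilyl trifluoromethanesulfonate, CC[Si](CC)(CC)OS(=O)(=O)C(F)(F)F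
Why: Bromine–lithium exchange with retention gives the oxygen-chelated alkenyllithium (Li cis to OBn, the geometry that resists β-elimination), which adds 1,2 to the ketone-like carbonyl next to the benzyloxy-bearing carbon (the other carbonyl is a deactivated vinylogous ester), as established for organolithium additions to 3-alkoxy-4-arylcyclobutenediones with in situ O-protection; the carbinol stereocentre forms as a racemate and is erased in step 6.

Step 6
Reactants: 16 3-(benzyloxy)-4-[(Z)-2-(benzyloxy)-1-(4-benzyloxyphenyl)ethenyl]-2-(4-benzyloxyphenyl)-4-(triethylsilyloxy)cyclobut-2-en-1-one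
Product: 19 3,6-bis(benzyloxy)-2,5-bis(4-benzyloxyphenyl)-4-(triethylsilyloxy)phenol, via dienylketene 17 (not isolated), via cyclohexadienone 18 (not isolated)
Conditions: degassed toluene (0.02 M), 110 °C, Ar (p-xylene, 138 °C if slow)
Reagents that add atoms: none
Why: Heating induces conrotatory 4π opening of the cyclobutenone (C1–C4 bond) to dienylketene 17, and disrotatory 6π electrocyclisation then joins the ketene carbon to the benzyloxy-bearing vinyl terminus (target C4–C5) to give dienone 18, which enolises irreversibly to the phenol. The closest known reaction type is the thermal ring expansion of squarate-derived 4-alkenyl-4-hydroxy or 4-silyloxy cyclobutenones to hydroquinones and their mono-protected forms (Moore rearrangement). The six-membered carbocycle is closed in a 6π-electrocyclic mode onto the sp ketene carbon, not by an ionic or radical cyclisation. No stereocentre is created: the racemic carbinol centre and the alkene geometry of 16 are both erased on aromatisation. The selectivity needed is torquoselectivity in the opening, secured by the strong preference of the C4 oxygen donor (OTES) to rotate outward, which swings the alkenyl arm inward next to the ketene; a wrong-way opening can only revert to 16, and the substituent sequence itself was fixed in step 5. The inward-pointing benzyloxy group at the closing terminus meets only the linear ketene carbon, so it should slow but not prevent closure.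

Step 7
Reactants: 19 3,6-bis(benzyloxy)-2,5-bis(4-benzyloxyphenyl)-4-(triethylsilyloxy)phenol; 20 3-phenylpropanoyl chloride
Product: 21 3,6-bis(benzyloxy)-2,5-bis(4-benzyloxyphenyl)-4-(triethylsilyloxy)phenyl 3-phenylpropanoate
Conditions: Et3N, DMAP (cat.), CH2Cl2, 0 °C → rt
Reagents that add atoms: none
Why: DMAP-catalysed O-acylation of the only free phenol, with the para oxygen blocked as its flanked silyl ether so that no statistical mixture can arise.

Step 8
Reactants: 21 3,6-bis(benzyloxy)-2,5-bis(4-benzyloxyphenyl)-4-(triethylsilyloxy)phenyl 3-phenylpropanoate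
Product: 22 3,6-bis(benzyloxy)-2,5-bis(4-benzyloxyphenyl)-4-hydroxyphenyl 3-phenylpropanoate
Conditions: HF·pyridine, THF/pyridine, 0 °C
Reagents that add atoms: none
Why: Fluoride-mediated cleavage of the aryl silyl ether under buffered, non-basic conditions that leave the aryl ester and the benzyl ethers untouched.

Step 9
Reactants: 23 ethyl (S)-3-hydroxybutanoate
Product: 24 ethyl (S)-3-(benzyloxy)butanoate
Conditions: BnOC(=NH)CCl3, TfOH (cat.), CH2Cl2/cyclohexane, 0 °C → rt
Reagents that add atoms: benzyl 2,2,2-trichloroacetimidate, N=C(OCc1ccccc1)C(Cl)(Cl)Cl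
Why: Acid-catalysed O-benzylation with the trichloroacetimidate avoids the elimination seen under basic benzylation and does not touch the C–O bond of the stereocentre, so the (S) configuration is carried through unchanged.

Step 10
Reactants: 24 ethyl (S)-3-(benzyloxy)butanoate
Product: 25 (S)-3-(benzyloxy)butanoic acid
Conditions: LiOH, THF/H2O, 0 °C → rt; then 1 M HCl
Reagents that add atoms: lithium hydroxide, [Li+].[OH-]
Why: Mild saponification of the ethyl ester at low temperature, where β-elimination of benzyloxide is slow and the stereocentre is not involved.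

Step 11
Reactants: 22 3,6-bis(benzyloxy)-2,5-bis(4-benzyloxyphenyl)-4-hydroxyphenyl 3-phenylpropanoate; 25 (S)-3-(benzyloxy)butanoic acid
Product: 26 2,5-bis(benzyloxy)-3,6-bis(4-benzyloxyphenyl)-4-[(3-phenylpropanoyl)oxy]phenyl (3S)-3-(benzyloxy)butanoate
Conditions: DCC, DMAP (cat.), CH2Cl2, 0 °C → rt
Reagents that add atoms: none
Why: Steglich esterification of the liberated phenol under near-neutral conditions, placed late so that the β-benzyloxy ester never meets strong base.

Step 12
Reactants: 26 2,5-bis(benzyloxy)-3,6-bis(4-benzyloxyphenyl)-4-[(3-phenylpropanoyl)oxy]phenyl (3S)-3-(benzyloxy)butanoate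
Product: 27 2,5-dihydroxy-3,6-bis(4-hydroxyphenyl)-4-[(3-phenylpropanoyl)oxy]phenyl (3S)-3-hydroxybutanoate (CNP0296884.1)
Conditions: H2 (1 atm), Pd(OH)2/C, EtOAc/THF, rt; filtration under Ar
Reagents that add atoms: none
Why: Catalytic hydrogenolysis should cleave the four aryl benzyl ethers and the alkyl benzyl ether under neutral conditions that neither hydrolyse nor shift the two aryl esters, and it leaves the (S) carbinol untouched.

Compound list
1 | squaric acid (3,4-dihydroxycyclobut-3-ene-1,2-dione) | O=C1C(O)=C(O)C1=O | starting material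
2 | dibenzyl squarate (3,4-bis(benzyloxy)cyclobut-3-ene-1,2-dione) | O=C1C(=O)C(OCc2ccccc2)=C1OCc1ccccc1 | intermediate
3 | 1-(benzyloxy)-4-bromobenzene | Brc1ccc(OCc2ccccc2)cc1 | starting material
4 | 4-(benzyloxy)phenyllithium | [Li]c1ccc(OCc2ccccc2)cc1 | intermediate
5 | lithium alkoxide of 2,3-bis(benzyloxy)-4-(4-benzyloxyphenyl)-4-hydroxycyclobut-2-en-1-one (racemic) | O=C1C(OCc2ccccc2)=C(OCc2ccccc2)C1(O[Li])c1ccc(OCc2ccccc2)cc1 | intermediate
6 | 2,3-bis(benzyloxy)-1-(4-benzyloxyphenyl)-4-oxocyclobut-2-en-1-yl trifluoroacetate (racemic) | O=C1C(OCc2ccccc2)=C(OCc2ccccc2)C1(OC(=O)C(F)(F)F)c1ccc(OCc2ccccc2)cc1 | intermediate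
7 | 3-(benzyloxy)-4-(4-benzyloxyphenyl)cyclobut-3-ene-1,2-dione | O=C1C(=O)C(OCc2ccccc2)=C1c1ccc(OCc2ccccc2)cc1 | intermediate
8 | 4-(benzyloxy)benzaldehyde | O=Cc1ccc(OCc2ccccc2)cc1 | starting material
9 | (benzyloxymethyl)triphenylphosphonium chloride | [Cl-].c1ccc(cc1)[P+](COCc1ccccc1)(c1ccccc1)c1ccccc1 | starting material
10 | (benzyloxymethylene)triphenylphosphorane | C(OCc1ccccc1)=P(c1ccccc1)(c1ccccc1)c1ccccc1 | intermediate
11 | 1-(benzyloxy)-4-[2-(benzyloxy)ethenyl]benzene (E/Z mixture) | C(=COCc1ccccc1)c1ccc(OCc2ccccc2)cc1 | intermediate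
12 | 1-(benzyloxy)-4-[2-(benzyloxy)-1,2-dibromoethyl]benzene (diastereomer mixture) | BrC(C(Br)OCc1ccccc1)c1ccc(OCc2ccccc2)cc1 | intermediate
13 | 1-(benzyloxy)-4-[(Z)-2-(benzyloxy)-1-bromoethenyl]benzene (Br cis to OBn) | Br/C(c1ccc(OCc2ccccc2)cc1)=C\OCc1ccccc1 | intermediate
14 | [(E)-2-(benzyloxy)-1-(4-benzyloxyphenyl)ethenyl]lithium (Li cis to OBn) | [Li]/C(c1ccc(OCc2ccccc2)cc1)=C\OCc1ccccc1 | intermediate
15 | lithium alkoxide of 3-(benzyloxy)-4-[(Z)-2-(benzyloxy)-1-(4-benzyloxyphenyl)ethenyl]-2-(4-benzyloxyphenyl)-4-hydroxycyclobut-2-en-1-one (racemic) | O=C1C(c2ccc(OCc3ccccc3)cc2)=C(OCc2ccccc2)C1(O[Li])/C(c1ccc(OCc2ccccc2)cc1)=C\OCc1ccccc1 | intermediate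
16 | 3-(benzyloxy)-4-[(Z)-2-(benzyloxy)-1-(4-benzyloxyphenyl)ethenyl]-2-(4-benzyloxyphenyl)-4-(triethylsilyloxy)cyclobut-2-en-1-one (racemic; ring carbon cis to OBn on the alkene) | O=C1C(c2ccc(OCc3ccccc3)cc2)=C(OCc2ccccc2)C1(O[Si](CC)(CC)CC)/C(c1ccc(OCc2ccccc2)cc1)=C\OCc1ccccc1 | intermediate
17 | 3,6-bis(benzyloxy)-2,5-bis(4-benzyloxyphenyl)-4-(triethylsilyloxy)hexa-1,3,5-trien-1-one (dienylketene; ketene carbon and alkenyl arm cis across C3=C4, C5=C6 geometry as in 16) | O=C=C(c1ccc(OCc2ccccc2)cc1)\C(OCc1ccccc1)=C(O[Si](CC)(CC)CC)/C(c1ccc(OCc2ccccc2)cc1)=C\OCc1ccccc1 | intermediate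
18 | 3,6-bis(benzyloxy)-2,5-bis(4-benzyloxyphenyl)-4-(triethylsilyloxy)cyclohexa-2,4-dien-1-one (racemic) | O=C1C(c2ccc(OCc3ccccc3)cc2)=C(OCc2ccccc2)C(O[Si](CC)(CC)CC)=C(c2ccc(OCc3ccccc3)cc2)C1OCc1ccccc1 | intermediate
19 | 3,6-bis(benzyloxy)-2,5-bis(4-benzyloxyphenyl)-4-(triethylsilyloxy)phenol | Oc1c(-c2ccc(OCc3ccccc3)cc2)c(OCc2ccccc2)c(O[Si](CC)(CC)CC)c(-c2ccc(OCc3ccccc3)cc2)c1OCc1ccccc1 | intermediate
20 | 3-phenylpropanoyl chloride | O=C(Cl)CCc1ccccc1 | starting material
21 | 3,6-bis(benzyloxy)-2,5-bis(4-benzyloxyphenyl)-4-(triethylsilyloxy)phenyl 3-phenylpropanoate | O=C(CCc1ccccc1)Oc1c(-c2ccc(OCc3ccccc3)cc2)c(OCc2ccccc2)c(O[Si](CC)(CC)CC)c(-c2ccc(OCc3ccccc3)cc2)c1OCc1ccccc1 | intermediate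
22 | 3,6-bis(benzyloxy)-2,5-bis(4-benzyloxyphenyl)-4-hydroxyphenyl 3-phenylpropanoate | O=C(CCc1ccccc1)Oc1c(-c2ccc(OCc3ccccc3)cc2)c(OCc2ccccc2)c(O)c(-c2ccc(OCc3ccccc3)cc2)c1OCc1ccccc1 | intermediate
23 | ethyl (S)-3-hydroxybutanoate | C[C@H](O)CC(=O)OCC | starting material
24 | ethyl (S)-3-(benzyloxy)butanoate | C[C@H](OCc1ccccc1)CC(=O)OCC | intermediate
25 | (S)-3-(benzyloxy)butanoic acid | C[C@H](OCc1ccccc1)CC(=O)O | intermediate
26 | 2,5-bis(benzyloxy)-3,6-bis(4-benzyloxyphenyl)-4-[(3-phenylpropanoyl)oxy]phenyl (3S)-3-(benzyloxy)butanoate | C[C@H](OCc1ccccc1)CC(=O)Oc1c(-c2ccc(OCc3ccccc3)cc2)c(OCc2ccccc2)c(OC(=O)CCc2ccccc2)c(-c2ccc(OCc3ccccc3)cc2)c1OCc1ccccc1 | intermediate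
27 | 2,5-dihydroxy-3,6-bis(4-hydroxyphenyl)-4-[(3-phenylpropanoyl)oxy]phenyl (3S)-3-hydroxybutanoate (CNP0296884.1) | C[C@H](O)CC(=O)Oc1c(O)c(-c2ccc(O)cc2)c(OC(=O)CCc2ccccc2)c(O)c1-c1ccc(O)cc1 | target

Total step count: 12. Longest linear sequence: 8 steps (1, 2, 5, 6, 7, 8, 11, 12 from squaric acid; equally 3, 4, 5, 6, 7, 8, 11, 12 from the aldehyde).

Steps most likely to fail

Step 5. The β-benzyloxy alkenyllithium may lose lithium benzyloxide to give the arylalkyne, or isomerise, before it adds, and in situ silylation of the congested tertiary alkoxide may stay incomplete. The fallback sets out from 13 and 7 and returns at 16. Bromine–magnesium exchange on 13 (i-PrMgCl·LiCl, THF, −20 °C) should give [(Z)-2-(benzyloxy)-1-(4-benzyloxyphenyl)ethenyl]magnesium chloride F1, a configurationally stable reagent far less prone to β-elimination. Addition of F1 to 7 at −40 °C and NH4Cl work-up should give the isolable tertiary alcohol 3-(benzyloxy)-4-[(Z)-2-(benzyloxy)-1-(4-benzyloxyphenyl)ethenyl]-2-(4-benzyloxyphenyl)-4-hydroxycyclobut-2-en-1-one F2. Separate silylation (TESOTf, 2,6-lutidine, CH2Cl2, −78 °C) then gives 16.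

Step 6. Inward rotation of the bulky arylvinyl arm may be disfavoured, or closure onto the benzyloxy-substituted terminus may be slow enough that the ketene is diverted into dimerisation or cycloaddition; the electron-rich phenol may also be oxidised during isolation. The fallback builds the same arene by cross-coupling instead of ring expansion, setting out from 3 and returning at 22:
- Lithiation of 3 (via 4), quenching with triisopropyl borate and dilute acid should give 4-(benzyloxy)phenylboronic acid F3.
- Tetrabromo-1,4-benzoquinone and sodium benzyloxide (two addition–elimination events, the second para to the first) should give 2,5-bis(benzyloxy)-3,6-dibromo-1,4-benzoquinone F4.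
- Two-fold Suzuki–Miyaura coupling of F4 with F3 (Pd(PPh3)4, K2CO3, dioxane, 80 °C) should give 2,5-bis(benzyloxy)-3,6-bis(4-benzyloxyphenyl)-1,4-benzoquinone F5.
- Dithionite reduction should give the centrosymmetric 2,5-bis(benzyloxy)-3,6-bis(4-benzyloxyphenyl)benzene-1,4-diol F6.
- Because the two hydroxyls of F6 are equivalent, one-fold acylation with 20 (1 equiv, Et3N, DMAP) can give only 22, besides separable bis-ester and recyclable diol.

Step 12. Hydrogenolysis of five benzyl ethers may stall at the flanked central ethers; during long exposure an acyl group may shift to a freshly released neighbouring hydroxyl, or the hydroquinone may be oxidised on handling. The fallback sets out from 26 and arrives directly at 27. It uses non-reductive Lewis-acid debenzylation with BCl3 and pentamethylbenzene as benzyl-cation scavenger (CH2Cl2, −78 °C), a fast, non-basic method known to spare aryl esters; no new compound arises on this detour (F0).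

Further compounds
F1 | step 5 | [(Z)-2-(benzyloxy)-1-(4-benzyloxyphenyl)ethenyl]magnesium chloride (Mg cis to OBn) | Cl[Mg]/C(c1ccc(OCc2ccccc2)cc1)=C\OCc1ccccc1
F2 | step 5 | 3-(benzyloxy)-4-[(Z)-2-(benzyloxy)-1-(4-benzyloxyphenyl)ethenyl]-2-(4-benzyloxyphenyl)-4-hydroxycyclobut-2-en-1-one (racemic) | O=C1C(c2ccc(OCc3ccccc3)cc2)=C(OCc2ccccc2)C1(O)/C(c1ccc(OCc2ccccc2)cc1)=C\OCc1ccccc1
F3 | step 6 | 4-(benzyloxy)phenylboronic acid | OB(O)c1ccc(OCc2ccccc2)cc1
F4 | step 6 | 2,5-bis(benzyloxy)-3,6-dibromo-1,4-benzoquinone | O=C1C(OCc2ccccc2)=C(Br)C(=O)C(OCc2ccccc2)=C1Br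
F5 | step 6 | 2,5-bis(benzyloxy)-3,6-bis(4-benzyloxyphenyl)-1,4-benzoquinone | O=C1C(OCc2ccccc2)=C(c2ccc(OCc3ccccc3)cc2)C(=O)C(OCc2ccccc2)=C1c1ccc(OCc2ccccc2)cc1
F6 | step 6 | 2,5-bis(benzyloxy)-3,6-bis(4-benzyloxyphenyl)benzene-1,4-diol | Oc1c(OCc2ccccc2)c(-c2ccc(OCc3ccccc3)cc2)c(O)c(OCc2ccccc2)c1-c1ccc(OCc2ccccc2)cc1
F0 | step 12 | none | none
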